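Two questions stand on the green flask: how much target and how much isomer of the product it holds at 3.0 d.

all flasks: gas 96 mM (held)
- green: substrate 0.25 M; the very flask that is asked about, followed so far
- violet: substrate 0.12 M; run made earlier
- flask: substrate 0.25 M; time 3.0 d

- green (time / h: target / %, isomer of the product / %): 2.50: 76.9, 10.0; 8.00: 89.8, 11.7; 15.0: 89.7, 12.3; 20.0: 88.7, 9.7
- violet (time / h: target / %, isomer of the product / %): 4.00: 87.5, 10.2; 10.0: 89.0, 10.5; 20.0: 91.4, 8.5; 48.0: 90.2, 10.1

(readings scatter by 1 percentage point)

* the target standing at 3.0 d, as a percentage of the substrate charged
* the isomer of the product standing at 3.0 d, as a percentage of the substrate charged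

- at the start none of reagent is dissolved
- the earlier runs were read with a standard deviation of 1 percentage point
- reactions considered so far: substrate <-> tight pair; gas <-> reagent; reagent + tight pair -> target; tight pair -> side product; reagent + loose pair -> isomer of the product; tight pair <-> loose pair

We carry one quantity, the split s, the isomer of the product standing per unit of target, a selectivity, taken as a reading with the scatter of the green readings from 8.00 h on: 0.126. These readings show no clear trend beyond the scatter of 1 percentage point, so we take them as the plateau and assume that the two products share the whole charge. As a first answer, target equal to the charge and isomer s times that add up to more than the charge. Going round again, we divide the charge by one plus s, which gives 88.8 % of target and 11.2 % of isomer.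

The forecast, reasoning that “3 days should simply be the plateau”, gives 89.5 % of target and 10.7 % of isomer, a little more target than ours.

The green flask gives 88.4 % of target and 11.3 % of isomer of the product.

    substrate ⇌ tight pair (K = 0.00860, k = 2.60 × 10⁻⁴ s⁻¹)
    gas ⇌ reagent, rate k2*(csat - [reagent]) (kL = 8.20 × 10⁻⁴ s⁻¹)
    reagent + tight pair → target (k = 4.10 M⁻¹ s⁻¹)
    tight pair → side product (k = 4.40 × 10⁻⁴ s⁻¹)
    reagent + loose pair → isomer of the product (k = 2.40 M⁻¹ s⁻¹)
    tight pair ⇌ loose pair (K = 1.40, k = 0.0250 s⁻¹)

The forecast holds, and the green flask already stood at 88.4 % of target at 0.600 d, with a largest change of 0 points over the second half of the time. Carried to a neighbouring flask charged with 0.62 M of substrate and read at the same time, s gives 88.8 % of target, but that flask holds 79.3 % of target and 20.0 % of isomer, a split of 0.252, twice s.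

The readings stem from a simulated flask for an exercise, noise included.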